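**Retrosynthetic overview**
- The four phenols are carried as benzyl ethers and released by a final hydrogenolysis. The propyl CH2 next to the methoxy-hydroxyphenyl ring comes from an aryl ketone removed through its tosylhydrazone.
- Key disconnection: the bond between the diarylmethine carbon and chroman C6. It is made by a rhodium-catalysed asymmetric 1,4-addition of a flavan-6-boronate (20 heavy atoms of the target) to a chalcone (19 heavy atoms), which sets the (R) centre.
- Flavan boronate: Claisen–Schmidt condensation of a resorcinol-derived bromosalicylaldehyde with a hydroquinone-derived acetophenone, C=C reduction, asymmetric ketone reduction, Mitsunobu ring closure with inversion (sets 2S), then borylation.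
- Chalcone: Claisen–Schmidt condensation of a resorcinol-derived acetophenone with a 4-bromophenol-derived aldehyde.
- Ring order: all benzene rings are bought (resorcinol, hydroquinone, 4-bromophenol). The only ring built is the pyran ring (ring C) of the chroman, closed before the fragment union.

Assumption: Ph-bod* is 2,5-diphenylbicyclo[2.2.2]octa-2,5-diene; the ligand hand in step 18 is assigned from the usual enone-face model (the (R,R) ligand, which gives (R)-3-phenylcyclohexanone, binds the α-Re face) and should be confirmed on first use.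

**Flavan fragment**

Step 1
Reactants: 1 resorcinol
Product: 3 2,4-dihydroxybenzaldehyde, via aryl iminium chloride 2 (not isolated)
Conditions: POCl3, DMF, MeCN, −15 °C → rt; then H2O, 50 °C
Reagents that add atoms: N,N-dimethylformamide CN(C)C=O; water O
Why: Vilsmeier–Haack formylation attacks C4 of resorcinol (para to one OH, ortho to the other) and the iminium salt is hydrolysed to the aldehyde.

Step 2
Reactants: 3 2,4-dihydroxybenzaldehyde
Product: 4 5-bromo-2,4-dihydroxybenzaldehyde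
Conditions: Br2 (1.0 eq), AcOH, 15–20 °C
Reagents that add atoms: bromine BrBr
Why: Electrophilic aromatic bromination goes to C5, para to the 2-OH and ortho to the 4-OH, and not to the C3 position flanked by two oxygens.

Step 3
Reactants: 4 5-bromo-2,4-dihydroxybenzaldehyde
Product: 5 4-(benzyloxy)-5-bromo-2-hydroxybenzaldehyde
Conditions: BnBr (1.05 eq), NaHCO3, MeCN, reflux
Reagents that add atoms: benzyl bromide BrCc1ccccc1
Why: Williamson etherification with a weak base alkylates only the more acidic free 4-OH, because the 2-OH is hydrogen-bonded to the aldehyde.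

Step 4
Reactants: 6 hydroquinone
Product: 7 1-(2,5-dihydroxyphenyl)ethanone
Conditions: AcOH, ZnCl2 (fused), 140 °C
Reagents that add atoms: acetic acid CC(=O)O
Why: Nencki-type Friedel–Crafts C-acylation of the symmetrical diphenol can give only one ortho-hydroxy ketone.

Step 5
Reactants: 7 1-(2,5-dihydroxyphenyl)ethanone
Product: 8 1-[5-(benzyloxy)-2-hydroxyphenyl]ethanone
Conditions: BnBr (1.0 eq), K2CO3, acetone, reflux
Reagents that add atoms: benzyl bromide BrCc1ccccc1
Why: Williamson etherification is selective for the free 5-OH because the 2-OH is chelated to the ketone.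

Step 6
Reactants: 8 1-[5-(benzyloxy)-2-hydroxyphenyl]ethanone
Product: 9 1-[5-(benzyloxy)-2-methoxyphenyl]ethanone
Conditions: MeI (3 eq), K2CO3, DMF, 40 °C
Reagents that add atoms: iodomethane CI
Why: Williamson methylation of the remaining chelated phenol proceeds under the more forcing DMF/excess MeI conditions.

Step 7
Reactants: 5 4-(benzyloxy)-5-bromo-2-hydroxybenzaldehyde; 9 1-[5-(benzyloxy)-2-methoxyphenyl]ethanone
Product: 10 (E)-3-[4-(benzyloxy)-5-bromo-2-hydroxyphenyl]-1-[5-(benzyloxy)-2-methoxyphenyl]prop-2-en-1-one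
Conditions: KOH (aq. 40%), EtOH, rt, 48 h; then AcOH to pH 5 at 0 °C
Reagents that add atoms: none
Why: Claisen–Schmidt condensation of the methyl ketone enolate with the non-enolisable aldehyde, followed by E1cB dehydration, gives the E-enone.

Step 8
Reactants: 10 (E)-2-hydroxychalcone
Product: 11 3-[4-(benzyloxy)-5-bromo-2-hydroxyphenyl]-1-[5-(benzyloxy)-2-methoxyphenyl]propan-1-one
Conditions: H2 (1 atm), 10% Pd/C (palladium on carbon), Ph2S (cat.), EtOAc, rt
Reagents that add atoms: none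
Why: Hydrogenation over sulfide-poisoned Pd/C reduces only the conjugated C=C and leaves the aryl bromide, benzyl ethers and aryl ketone intact.

Step 9
Reactants: 11 dihydrochalcone
Product: 12 (1R)-3-[4-(benzyloxy)-5-bromo-2-hydroxyphenyl]-1-[5-(benzyloxy)-2-methoxyphenyl]propan-1-ol
Conditions: RuCl(p-cymene)[(R,R)-TsDPEN] (1 mol%), HCO2H/Et3N (5:2), EtOAc, 40 °C
Reagents that add atoms: none
Why: Noyori–Ikariya asymmetric transfer hydrogenation tolerates the free phenol, and the (R,R) catalyst delivers hydride to the Si face of the aryl ketone to give the (R) carbinol, as with acetophenone.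

Step 10
Reactants: 12 (1R)-diarylpropanol
Product: 13 (2S)-7-(benzyloxy)-2-[5-(benzyloxy)-2-methoxyphenyl]-6-bromo-3,4-dihydro-2H-chromene
Conditions: PPh3, DIAD, THF, 0 °C → rt
Reagents that add atoms: none
Why: Intramolecular Mitsunobu etherification closes the pyran ring by SN2 attack of the phenol on the activated benzylic carbinol with inversion, turning (R) into (2S).

Step 11
Reactants: 13 (2S)-6-bromoflavan
Product: 14 (2S)-7-(benzyloxy)-2-[5-(benzyloxy)-2-methoxyphenyl]-6-(4,4,5,5-tetramethyl-1,3,2-dioxaborolan-2-yl)-3,4-dihydro-2H-chromene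
Conditions: B2pin2, PdCl2(dppf) (5 mol%), KOAc, 1,4-dioxane, 90 °C
Reagents that add atoms: bis(pinacolato)diboron CC1(C)OB(OC1(C)C)B1OC(C)(C)C(C)(C)O1
Why: Miyaura borylation replaces the aryl bromide by a pinacol boronate without touching the C2 stereocentre or the ethers.

**Chalcone fragment**

Step 12
Reactants: 1 resorcinol
Product: 15 1-(2,4-dihydroxyphenyl)ethanone
Conditions: AcOH, ZnCl2 (fused), 140 °C
Reagents that add atoms: acetic acid CC(=O)O
Why: Nencki Friedel–Crafts acylation occurs at C4 of resorcinol, activated by both hydroxyls.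

Step 13
Reactants: 15 1-(2,4-dihydroxyphenyl)ethanone
Product: 16 1-[4-(benzyloxy)-2-hydroxyphenyl]ethanone
Conditions: BnBr (1.0 eq), K2CO3, acetone, reflux
Reagents that add atoms: benzyl bromide BrCc1ccccc1
Why: Williamson etherification takes the free 4-OH because the 2-OH is chelated to the ketone.

Step 14
Reactants: 16 1-[4-(benzyloxy)-2-hydroxyphenyl]ethanone
Product: 17 1-[4-(benzyloxy)-2-methoxyphenyl]ethanone
Conditions: MeI (3 eq), K2CO3, DMF, 40 °C
Reagents that add atoms: iodomethane CI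
Why: Williamson methylation of the chelated phenol installs the methoxy group that is kept to the end.

Step 15
Reactants: 18 4-bromophenol
Product: 19 1-(benzyloxy)-4-bromobenzene
Conditions: BnBr, K2CO3, acetone, reflux
Reagents that add atoms: benzyl bromide BrCc1ccccc1
Why: Williamson etherification of a simple phenol.

Step 16
Reactants: 19 1-(benzyloxy)-4-bromobenzene
Product: 22 4-(benzyloxy)benzaldehyde, via [4-(benzyloxy)phenyl]lithium 20 (not isolated), via lithium hemiaminal alkoxide 21 (not isolated)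
Conditions: n-BuLi, THF, −78 °C; DMF, −78 → 0 °C; then H2O
Reagents that add atoms: N,N-dimethylformamide CN(C)C=O
Why: Bromine–lithium exchange followed by Bouveault formylation with DMF, whose tetrahedral adduct collapses to the aldehyde on aqueous quench.

Step 17
Reactants: 17 1-[4-(benzyloxy)-2-methoxyphenyl]ethanone; 22 4-(benzyloxy)benzaldehyde
Product: 23 (E)-1-[4-(benzyloxy)-2-methoxyphenyl]-3-[4-(benzyloxy)phenyl]prop-2-en-1-one
Conditions: KOH (aq.), EtOH, rt
Reagents that add atoms: none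
Why: Claisen–Schmidt condensation gives the thermodynamically favoured E-chalcone.

**Fragment union and end game**

Step 18
Reactants: 14 (2S)-flavan-6-boronate (1.2 eq); 23 (E)-chalcone
Product: 24 (3R)-1-[4-(benzyloxy)-2-methoxyphenyl]-3-[4-(benzyloxy)phenyl]-3-{(2S)-7-(benzyloxy)-2-[5-(benzyloxy)-2-methoxyphenyl]-3,4-dihydro-2H-chromen-6-yl}propan-1-one
Conditions: [RhCl(C2H4)2]2 (2.5 mol%), (R,R)-Ph-bod* (5.5 mol%), KOH (0.5 eq, aq.), 1,4-dioxane/H2O 10:1, 50 °C
Reagents that add atoms: none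
Why: Hayashi–Miyaura rhodium-catalysed asymmetric 1,4-addition, in which the chiral diene binds the enone on its α-Re face so the aryl is delivered to the Re face of the β-carbon, giving (R) under catalyst control with the remote C2 centre untouched.

Step 19
Reactants: 24 (3R)-β,β-diaryl ketone
Product: 25 4-methylbenzenesulfonohydrazone of 24 (E/Z mixture at C=N)
Conditions: TsNHNH2 (1.5 eq), PPTS (cat.), EtOH/THF, 70 °C
Reagents that add atoms: 4-methylbenzenesulfonohydrazide Cc1ccc(cc1)S(=O)(=O)NN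
Why: Simple carbonyl condensation gives the tosylhydrazone with no change at either stereocentre.

Step 20
Reactants: 25 tosylhydrazone
Product: 28 (2S)-7-(benzyloxy)-6-{(1R)-3-[4-(benzyloxy)-2-methoxyphenyl]-1-[4-(benzyloxy)phenyl]propyl}-2-[5-(benzyloxy)-2-methoxyphenyl]-3,4-dihydro-2H-chromene, via N-boryl tosylhydrazide 26 (not isolated), via alkyl diazene 27 (not isolated)
Conditions: catecholborane (3 eq), CHCl3, 0 °C → rt; then NaOAc·3H2O, reflux
Reagents that add atoms: none
Why: Kabalka (Caglioti-type) deoxygenation, in which C=N hydroboration, acetate-induced sulfinate loss and N2 extrusion from the diazene give the CH2 without any benzylic cation that could open the flavan or scramble a stereocentre.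

Step 21
Reactants: 28 tetrabenzyl ether
Product: 29 (2S)-6-[(1R)-1-(4-hydroxyphenyl)-3-(4-hydroxy-2-methoxyphenyl)propyl]-2-(5-hydroxy-2-methoxyphenyl)-3,4-dihydro-2H-chromen-7-ol
Conditions: H2 (1 atm), 10% Pd/C (palladium on carbon), EtOAc/MeOH 1:1, rt
Reagents that add atoms: none
Why: Neutral hydrogenolysis cleaves the four O-benzyl ethers while the methyl ethers, the chroman C2–O bond and both stereocentres are retained.

**Compound list**

1 | resorcinol | Oc1cccc(O)c1 | starting material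
2 | [(2,4-dihydroxyphenyl)methylidene]dimethyliminium chloride | C[N+](C)=Cc1ccc(O)cc1O.[Cl-] | intermediate (not isolated)
3 | 2,4-dihydroxybenzaldehyde | O=Cc1ccc(O)cc1O | intermediate
4 | 5-bromo-2,4-dihydroxybenzaldehyde | O=Cc1cc(Br)c(O)cc1O | intermediate
5 | 4-(benzyloxy)-5-bromo-2-hydroxybenzaldehyde | O=Cc1cc(Br)c(OCc2ccccc2)cc1O | intermediate
6 | hydroquinone | Oc1ccc(O)cc1 | starting material
7 | 1-(2,5-dihydroxyphenyl)ethanone | CC(=O)c1cc(O)ccc1O | intermediate
8 | 1-[5-(benzyloxy)-2-hydroxyphenyl]ethanone | CC(=O)c1cc(OCc2ccccc2)ccc1O | intermediate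
9 | 1-[5-(benzyloxy)-2-methoxyphenyl]ethanone | COc1ccc(OCc2ccccc2)cc1C(C)=O | intermediate
10 | (E)-3-[4-(benzyloxy)-5-bromo-2-hydroxyphenyl]-1-[5-(benzyloxy)-2-methoxyphenyl]prop-2-en-1-one | COc1ccc(OCc2ccccc2)cc1C(=O)/C=C/c1cc(Br)c(OCc2ccccc2)cc1O | intermediate
11 | 3-[4-(benzyloxy)-5-bromo-2-hydroxyphenyl]-1-[5-(benzyloxy)-2-methoxyphenyl]propan-1-one | COc1ccc(OCc2ccccc2)cc1C(=O)CCc1cc(Br)c(OCc2ccccc2)cc1O | intermediate
12 | (1R)-3-[4-(benzyloxy)-5-bromo-2-hydroxyphenyl]-1-[5-(benzyloxy)-2-methoxyphenyl]propan-1-ol | COc1ccc(OCc2ccccc2)cc1[C@H](O)CCc1cc(Br)c(OCc2ccccc2)cc1O | intermediate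
13 | (2S)-7-(benzyloxy)-2-[5-(benzyloxy)-2-methoxyphenyl]-6-bromo-3,4-dihydro-2H-chromene | COc1ccc(OCc2ccccc2)cc1[C@@H]1CCc2cc(Br)c(OCc3ccccc3)cc2O1 | intermediate
14 | (2S)-7-(benzyloxy)-2-[5-(benzyloxy)-2-methoxyphenyl]-6-(4,4,5,5-tetramethyl-1,3,2-dioxaborolan-2-yl)-3,4-dihydro-2H-chromene | COc1ccc(OCc2ccccc2)cc1[C@@H]1CCc2cc(B3OC(C)(C)C(C)(C)O3)c(OCc3ccccc3)cc2O1 | intermediate
15 | 1-(2,4-dihydroxyphenyl)ethanone | CC(=O)c1ccc(O)cc1O | intermediate
16 | 1-[4-(benzyloxy)-2-hydroxyphenyl]ethanone | CC(=O)c1ccc(OCc2ccccc2)cc1O | intermediate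
17 | 1-[4-(benzyloxy)-2-methoxyphenyl]ethanone | COc1cc(OCc2ccccc2)ccc1C(C)=O | intermediate
18 | 4-bromophenol | Oc1ccc(Br)cc1 | starting material
19 | 1-(benzyloxy)-4-bromobenzene | Brc1ccc(OCc2ccccc2)cc1 | intermediate
20 | [4-(benzyloxy)phenyl]lithium | [Li]c1ccc(OCc2ccccc2)cc1 | intermediate (not isolated)
21 | lithium [4-(benzyloxy)phenyl](dimethylamino)methanolate | CN(C)C([O-])c1ccc(OCc2ccccc2)cc1.[Li+] | intermediate (not isolated)
22 | 4-(benzyloxy)benzaldehyde | O=Cc1ccc(OCc2ccccc2)cc1 | intermediate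
23 | (E)-1-[4-(benzyloxy)-2-methoxyphenyl]-3-[4-(benzyloxy)phenyl]prop-2-en-1-one | COc1cc(OCc2ccccc2)ccc1C(=O)/C=C/c1ccc(OCc2ccccc2)cc1 | intermediate
24 | (3R)-1-[4-(benzyloxy)-2-methoxyphenyl]-3-[4-(benzyloxy)phenyl]-3-{(2S)-7-(benzyloxy)-2-[5-(benzyloxy)-2-methoxyphenyl]-3,4-dihydro-2H-chromen-6-yl}propan-1-one | COc1cc(OCc2ccccc2)ccc1C(=O)C[C@H](c1ccc(OCc2ccccc2)cc1)c1cc2c(cc1OCc1ccccc1)O[C@H](c1cc(OCc3ccccc3)ccc1OC)CC2 | intermediate
25 | 4-methylbenzenesulfonohydrazone of 24 (E/Z mixture at C=N; 3R, 2S retained) | COc1cc(OCc2ccccc2)ccc1C(=NNS(=O)(=O)c1ccc(C)cc1)C[C@H](c1ccc(OCc2ccccc2)cc1)c1cc2c(cc1OCc1ccccc1)O[C@H](c1cc(OCc3ccccc3)ccc1OC)CC2 | intermediate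
26 | N-(1,3,2-benzodioxaborol-2-yl)-N'-tosyl hydrazine from hydroboration of 25 (both epimers at the new CH–N carbon) | COc1cc(OCc2ccccc2)ccc1C(N(B1Oc2ccccc2O1)NS(=O)(=O)c1ccc(C)cc1)C[C@H](c1ccc(OCc2ccccc2)cc1)c1cc2c(cc1OCc1ccccc1)O[C@H](c1cc(OCc3ccccc3)ccc1OC)CC2 | intermediate (not isolated)
27 | monoalkyl diazene R2CH–N=NH from 26 (both epimers at the CH–N carbon) | COc1cc(OCc2ccccc2)ccc1C(N=N)C[C@H](c1ccc(OCc2ccccc2)cc1)c1cc2c(cc1OCc1ccccc1)O[C@H](c1cc(OCc3ccccc3)ccc1OC)CC2 | intermediate (not isolated)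
28 | (2S)-7-(benzyloxy)-6-{(1R)-3-[4-(benzyloxy)-2-methoxyphenyl]-1-[4-(benzyloxy)phenyl]propyl}-2-[5-(benzyloxy)-2-methoxyphenyl]-3,4-dihydro-2H-chromene | COc1cc(OCc2ccccc2)ccc1CC[C@H](c1ccc(OCc2ccccc2)cc1)c1cc2c(cc1OCc1ccccc1)O[C@H](c1cc(OCc3ccccc3)ccc1OC)CC2 | intermediate
29 | (2S)-6-[(1R)-1-(4-hydroxyphenyl)-3-(4-hydroxy-2-methoxyphenyl)propyl]-2-(5-hydroxy-2-methoxyphenyl)-3,4-dihydro-2H-chromen-7-ol | COc1cc(O)ccc1CC[C@H](c1ccc(O)cc1)c1cc2c(cc1O)O[C@H](c1cc(O)ccc1OC)CC2 | target

**Step count and risks**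

Total steps: 21. Longest linear sequence: 12 steps (1, 2, 3, 7, 8, 9, 10, 11, 18, 19, 20, 21; the path through steps 4, 5, 6 is equally long).

Most likely to fail:

Step 10 (Mitsunobu ring closure). The ortho-methoxy group stabilises a benzylic cation, so SN1 leakage or styrene formation could erode the ee set in step 9. The fallback sets out from 11 and comes back at 13. Acid-catalysed cyclodehydration of 11 (p-TsOH, toluene, Dean–Stark) gives 7-(benzyloxy)-2-[5-(benzyloxy)-2-methoxyphenyl]-6-bromo-4H-chromene F1. Its enol-ether C2=C3 bond is then hydrogenated asymmetrically (H2, 50 bar, [Ir(cod)(tBu-PHOX)]BArF, CH2Cl2, the ligand antipode that gives the 2S product) to deliver 13 directly. The stereocentre is then set by the hydrogenation catalyst and no substitution at the benzylic carbon is needed.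

Step 18 (rhodium-catalysed 1,4-addition). The ortho-benzyloxy, electron-rich boronate 14 may transmetalate slowly and protodeboronate, and it is the more valuable partner. The fallback exchanges the roles of the two aryl groups; it sets out from 13 (using 17 and 19 as well) and comes back at 24. Bromine–lithium exchange on 13 (n-BuLi, THF, −78 °C) gives the 6-lithio flavan F2. DMF converts it into the lithium hemiaminal alkoxide F3, and aqueous quench releases (2S)-7-(benzyloxy)-2-[5-(benzyloxy)-2-methoxyphenyl]-3,4-dihydro-2H-chromene-6-carbaldehyde F4. Claisen–Schmidt condensation of F4 with 17 (KOH, EtOH) gives (E)-1-[4-(benzyloxy)-2-methoxyphenyl]-3-{(2S)-7-(benzyloxy)-2-[5-(benzyloxy)-2-methoxyphenyl]-3,4-dihydro-2H-chromen-6-yl}prop-2-en-1-one F5. Separately, Miyaura borylation of 19 (B2pin2, PdCl2(dppf), KOAc, dioxane) gives 2-[4-(benzyloxy)phenyl]-4,4,5,5-tetramethyl-1,3,2-dioxaborolane F6, an unhindered boronate that can be used in excess. Rhodium-catalysed addition of F6 to F5 with [RhCl(C2H4)2]2 and (S,S)-Ph-bod* (the opposite hand, because the incoming aryl is now the lower-priority one) gives 24.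

Step 20 (tosylhydrazone reduction). The hydrazone of a hindered, very electron-rich aryl ketone may reduce sluggishly or give styrene by Bamford–Stevens elimination. The fallback sets out from 24 and comes back at 29, by-passing 25 to 28. NaBH4 (MeOH/THF, 0 °C) reduces 24 to (3R)-1-[4-(benzyloxy)-2-methoxyphenyl]-3-[4-(benzyloxy)phenyl]-3-{(2S)-7-(benzyloxy)-2-[5-(benzyloxy)-2-methoxyphenyl]-3,4-dihydro-2H-chromen-6-yl}propan-1-ol F7 (both carbinol epimers, inconsequential). Hydrogenation of F7 (H2, Pd/C, EtOAc/EtOH, cat. AcOH) then cleaves the four benzyl ethers and the doubly oxygen-activated benzylic C–OH in one operation. The precedent is the hydrogenolysis of flavan-4-ols to flavans with the C2–O bond intact.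

**Further compounds**

F1 | step 10 | 7-(benzyloxy)-2-[5-(benzyloxy)-2-methoxyphenyl]-6-bromo-4H-chromene | COc1ccc(OCc2ccccc2)cc1C1=CCc2cc(Br)c(OCc3ccccc3)cc2O1
F2 | step 18 | {(2S)-7-(benzyloxy)-2-[5-(benzyloxy)-2-methoxyphenyl]-3,4-dihydro-2H-chromen-6-yl}lithium | COc1ccc(OCc2ccccc2)cc1[C@@H]1CCc2cc([Li])c(OCc3ccccc3)cc2O1
F3 | step 18 | lithium {(2S)-7-(benzyloxy)-2-[5-(benzyloxy)-2-methoxyphenyl]-3,4-dihydro-2H-chromen-6-yl}(dimethylamino)methanolate | COc1ccc(OCc2ccccc2)cc1[C@@H]1CCc2cc(C([O-])N(C)C)c(OCc3ccccc3)cc2O1.[Li+]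
F4 | step 18 | (2S)-7-(benzyloxy)-2-[5-(benzyloxy)-2-methoxyphenyl]-3,4-dihydro-2H-chromene-6-carbaldehyde | COc1ccc(OCc2ccccc2)cc1[C@@H]1CCc2cc(C=O)c(OCc3ccccc3)cc2O1
F5 | step 18 | (E)-1-[4-(benzyloxy)-2-methoxyphenyl]-3-{(2S)-7-(benzyloxy)-2-[5-(benzyloxy)-2-methoxyphenyl]-3,4-dihydro-2H-chromen-6-yl}prop-2-en-1-one | COc1cc(OCc2ccccc2)ccc1C(=O)/C=C/c1cc2c(cc1OCc1ccccc1)O[C@H](c1cc(OCc3ccccc3)ccc1OC)CC2
F6 | step 18 | 2-[4-(benzyloxy)phenyl]-4,4,5,5-tetramethyl-1,3,2-dioxaborolane | CC1(C)OB(OC1(C)C)c1ccc(OCc2ccccc2)cc1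
F7 | step 20 | (3R)-1-[4-(benzyloxy)-2-methoxyphenyl]-3-[4-(benzyloxy)phenyl]-3-{(2S)-7-(benzyloxy)-2-[5-(benzyloxy)-2-methoxyphenyl]-3,4-dihydro-2H-chromen-6-yl}propan-1-ol (both C1 epimers) | COc1cc(OCc2ccccc2)ccc1C(O)C[C@H](c1ccc(OCc2ccccc2)cc1)c1cc2c(cc1OCc1ccccc1)O[C@H](c1cc(OCc3ccccc3)ccc1OC)CC2
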